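**Retrosynthetic overview**
1. Both 4-pyranone rings are the same building block, 2,6-diethyl-3,5-dimethyl-4-pyranone 4. It is closed once, in step 1, by C–O cyclodehydration and used twice (ring A once, ring B once); no other permanent ring is made.
2. Key disconnection: the Cd–O bond. The Cd carbinol and the E Ce=Cf alkene come from a Cf allylic alcohol by Re2O7-catalysed 1,3-hydroxyl transposition, trapped with the Cb hydroxyl as an all-cis acetal under thermodynamic control.
3. Cf–Cg: lateral aldol of the ring B fragment 8 onto enal 17, allylic oxidation, then a dynamic kinetic resolution (DKR) hydrogenation that fixes Cg.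
4. Ca–Cb: lateral aldol of 4 onto the Roche aldehyde 11 (sets Ca and Cb from Cc). Ch/Ci: lateral acylation of 4, then DKR hydrogenation.
5. Order of ring events: pyranone (step 1), temporary 1,3-dioxane closed in step 12 and opened in step 13.

Assumption and lettering: 5, 9, 15 and both enantiomers of RuCl2(xylbinap)(daipen) are bought; chain carbons are lettered ring A–Ca(Me)–Cb(OH)–Cc(Me)–Cd(OH)–Ce(Me)=Cf–Cg(Me)–ring B–Ch(Me)–Ci(OH)–Et.

**Route**

Step 1
Reactants: 1 pentan-3-one; 2 propanoic acid (2.2 equiv)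
Product: 4 2,6-diethyl-3,5-dimethyl-4H-pyran-4-one, via 4,6-dimethylnonane-3,5,7-trione 3 (not isolated)
Conditions: polyphosphoric acid, 95 °C, 4 h
Reagents that add atoms: none
Why: Polyphosphoric acid activates 2 as a mixed anhydride that C-acylates both α-carbons of 1, and the 1,3,5-triketone closes by enol O-attack and loss of water (acid-mediated 4-pyranone cyclodehydration, a C–O ring closure).

Step 2
Reactants: 4 2,6-diethyl-3,5-dimethyl-4H-pyran-4-one; 5 N-methoxy-N-methylpropanamide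
Product: 7 2-ethyl-3,5-dimethyl-6-(3-oxopentan-2-yl)-4H-pyran-4-one (racemic), via lateral sodium dienolate 6 (not isolated)
Conditions: 4 (2.2 equiv), NaN(SiMe3)2 (2.1 equiv), THF, −78 °C; then 5 (1.0 equiv), −78 → 0 °C; aq. NH4Cl; excess 4 recovered
Reagents that add atoms: none
Why: Lateral (vinylogous) deprotonation of one ethyl CH2 by the silylamide gives the sodium dienolate, which is C-acylated by the Weinreb amide (Claisen-type lateral acylation); the second equivalent of dienolate takes up the acidic Ch–H of the product, so no free amide base is left to attack 5 and the product enolate cannot add a second time.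

Step 3
Reactants: 7 2-ethyl-3,5-dimethyl-6-(3-oxopentan-2-yl)-4H-pyran-4-one
Product: 8 2-ethyl-6-[(2R,3R)-3-hydroxypentan-2-yl]-3,5-dimethyl-4H-pyran-4-one
Conditions: trans-RuCl2[(S)-xylbinap][(S)-daipen] (1 mol %), KOtBu (10 mol %), H2 (10 atm), iPrOH, 30 °C
Reagents that add atoms: none
Why: Proposed new method: DKR hydrogenation of an α-(4-oxopyran-2-yl) ketone, in which the Ch–H flanked by ketone and pyranone (a vinylogous β-dicarbonyl) racemises under alkoxide faster than outer-sphere hydride transfer, the catalyst delivers hydride to the Si face of the carbonyl and the Felkin–Anh preference (pyranonyl group anti to hydride) selects the enantiomer that gives the anti (2R,3R) alcohol; the closest known reaction is the Noyori DKR hydrogenation of α-substituted ketones and β-keto esters, and the catalyst sense is assigned by analogy with acetophenone.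

Step 4
Reactants: 9 methyl (R)-3-hydroxy-2-methylpropanoate
Product: 10 methyl (R)-3-[(tert-butyldimethylsilyl)oxy]-2-methylpropanoate
Conditions: TBSCl, imidazole, CH2Cl2, 0 °C → rt
Reagents that add atoms: tert-butyldimethylsilyl chloride CC(C)(C)[Si](C)(C)Cl
Why: Standard silylation of the primary alcohol; Cc comes from the chiral pool and is untouched.

Step 5
Reactants: 10 methyl (R)-3-[(tert-butyldimethylsilyl)oxy]-2-methylpropanoate
Product: 11 (R)-3-[(tert-butyldimethylsilyl)oxy]-2-methylpropanal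
Conditions: iBu2AlH (1.05 equiv), CH2Cl2, −78 °C; aq. KNaC4H4O6; used at once
Reagents that add atoms: none
Why: Partial ester reduction at −78 °C stops at the aluminium hemiacetal, which releases the aldehyde on work-up without touching the α-stereocentre.

Step 6
Reactants: 4 2,6-diethyl-3,5-dimethyl-4H-pyran-4-one; 11 (R)-3-[(tert-butyldimethylsilyl)oxy]-2-methylpropanal
Product: 13 6-[(2S,3S,4R)-5-[(tert-butyldimethylsilyl)oxy]-3-hydroxy-4-methylpentan-2-yl]-2-ethyl-3,5-dimethyl-4H-pyran-4-one, via lateral lithium dienolate 12 (not isolated)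
Conditions: 4 (1.2 equiv), LiN(iPr)2 (1.2 equiv), THF, −78 °C; then 11, −78 °C, 1 h; aq. NH4Cl at −78 °C
Reagents that add atoms: none
Why: Vinylogous (lateral) aldol addition in which the lithium dienolate attacks the Felkin–Anh face of the α-methyl aldehyde (Cb–OH syn to Cc–Me) through an open synclinal transition state with the aldehyde chain anti to the pyranylidene ring, giving Ca/Cb anti; the tight lithium aldolate resists retro-aldol until the cold quench.

Step 7
Reactants: 13 6-[(2S,3S,4R)-5-[(tert-butyldimethylsilyl)oxy]-3-hydroxy-4-methylpentan-2-yl]-2-ethyl-3,5-dimethyl-4H-pyran-4-one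
Product: 14 6-[(2S,3S,4R)-3,5-dihydroxy-4-methylpentan-2-yl]-2-ethyl-3,5-dimethyl-4H-pyran-4-one
Conditions: Bu4NF, AcOH, THF, 0 °C → rt
Reagents that add atoms: none
Why: Fluoride desilylation, buffered with AcOH so that the β-hydroxy pyranone does not undergo retro-aldol or elimination.

Step 8
Reactants: 14 6-[(2S,3S,4R)-3,5-dihydroxy-4-methylpentan-2-yl]-2-ethyl-3,5-dimethyl-4H-pyran-4-one; 15 2-(triphenylphosphoranylidene)propanal
Product: 17 (2E,4R,5S,6S)-6-(6-ethyl-3,5-dimethyl-4-oxo-4H-pyran-2-yl)-5-hydroxy-2,4-dimethylhept-2-enal, via hydroxy aldehyde 16 (not isolated)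
Conditions: TEMPO (10 mol %), PhI(OAc)2 (1.1 equiv), CH2Cl2, rt; then 15 (1.5 equiv), 40 °C
Reagents that add atoms: none
Why: Oxoammonium oxidation is selective for the primary alcohol, and the stabilised ylide then gives the E trisubstituted enal (Wittig reaction) under neutral conditions that spare the Cc stereocentre and the free Cb hydroxyl.

Step 9
Reactants: 8 2-ethyl-6-[(2R,3R)-3-hydroxypentan-2-yl]-3,5-dimethyl-4H-pyran-4-one; 17 (2E,4R,5S,6S)-6-(6-ethyl-3,5-dimethyl-4-oxo-4H-pyran-2-yl)-5-hydroxy-2,4-dimethylhept-2-enal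
Product: 19 2-ethyl-6-[(2S,3S,4R,5E)-3,7-dihydroxy-8-{6-[(2R,3R)-3-hydroxypentan-2-yl]-3,5-dimethyl-4-oxo-4H-pyran-2-yl}-4,6-dimethylnon-5-en-2-yl]-3,5-dimethyl-4H-pyran-4-one (Cf/Cg diastereomer mixture), via dilithium dianion 18 (not isolated)
Conditions: 8 (2.2 equiv), LiN(iPr)2 (4.4 equiv), THF, −78 °C; then 17, −78 °C; aq. NH4Cl; excess 8 recovered
Reagents that add atoms: none
Why: Lateral aldol 1,2-addition of the dianion (alkoxide plus carbanion at the remaining ethyl CH2) to the enal; Cf and Cg are left uncontrolled on purpose because Cf is oxidised in step 10 and Cg is reset in step 11.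

Step 10
Reactants: 19 Cf/Cg diastereomer mixture of the Cf allylic alcohol
Product: 20 2-ethyl-6-[(2S,3S,4R,5E)-3-hydroxy-8-{6-[(2R,3R)-3-hydroxypentan-2-yl]-3,5-dimethyl-4-oxo-4H-pyran-2-yl}-4,6-dimethyl-7-oxonon-5-en-2-yl]-3,5-dimethyl-4H-pyran-4-one (Cg epimer mixture)
Conditions: MnO2 (20 equiv), CH2Cl2, rt
Reagents that add atoms: none
Why: Chemoselective allylic alcohol oxidation by MnO2 (the saturated Cb and Ci carbinols are not allylic) gives the enone whose Cg–H, flanked by ketone and pyranone, is configurationally labile.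

Step 11
Reactants: 20 enone (Cg epimer mixture)
Product: 21 2-ethyl-6-[(2S,3S,4R,5E,7S,8R)-3,7-dihydroxy-8-{6-[(2R,3R)-3-hydroxypentan-2-yl]-3,5-dimethyl-4-oxo-4H-pyran-2-yl}-4,6-dimethylnon-5-en-2-yl]-3,5-dimethyl-4H-pyran-4-one
Conditions: trans-RuCl2[(R)-xylbinap][(R)-daipen] (2 mol %), K2CO3 (20 mol %), H2 (10 atm), iPrOH, 25 °C
Reagents that add atoms: none
Why: Proposed new method: DKR hydrogenation of an α-(4-oxopyran-2-yl) enone, in which the hydride formed from RuCl2(xylbinap)(daipen) reduces only C=O, adds to the Re face with the alkenyl group as the recognised unsaturated substituent, and Cg epimerises through the dienolate under carbonate so that the Felkin–Anh-matched epimer is drained to the anti (Cf S, Cg R) alcohol; the closest known reactions are the Noyori hydrogenation of α,β-unsaturated ketones to allylic alcohols and the DKR hydrogenation of α-substituted ketones.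

Step 12
Reactants: 21 (7S,8R) anti allylic alcohol
Product: 23 anisylidene acetal of the target across the Cb and Cd oxygens [all-cis (2R,4S,5S,6R)-2-(4-methoxyphenyl)-5-methyl-1,3-dioxane; C4 = Cb bears the (1S)-1-(ring A)ethyl group; C6 = Cd bears the (2E,4R)-4-(ring B)pent-2-en-2-yl group], via transposed triol 22 (not isolated)
Conditions: Re2O7 (5 mol %), 4-MeOC6H4CH(OMe)2 (1.5 equiv), CH2Cl2, 0 °C → rt, 12 h; Et3N quench
Reagents that add atoms: 4-methoxybenzaldehyde dimethyl acetal COc1ccc(C(OC)OC)cc1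
Why: Key C–O bond formation by Re2O7-catalysed [3,3] 1,3-transposition of the allylic perrhenate ester (Osborn–Grubbs-type catalysis with Zakarian-type acetal trapping); under these equilibrating conditions the Cd–O bond settles in the one dioxane whose Cb, Cd and aryl groups are all equatorial (Cd R, syn to Cb, only the Cc methyl axial), the new Ce=Cf alkene is the less strained E isomer and the Cf stereocentre is erased.

Step 13
Reactants: 23 anisylidene acetal
Product: 24 2-ethyl-6-[(2S,3S,4S,5R,6E,8R)-3,5-dihydroxy-8-{6-[(2R,3R)-3-hydroxypentan-2-yl]-3,5-dimethyl-4-oxo-4H-pyran-2-yl}-4,6-dimethylnon-6-en-2-yl]-3,5-dimethyl-4H-pyran-4-one (target)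
Conditions: AcOH/THF/H2O (3:1:1), 35 °C
Reagents that add atoms: none
Why: Mild acid hydrolysis of the electron-rich anisylidene acetal (acetal hydrolysis) frees the syn-1,3-diol without ionising the allylic alcohol or dehydrating the β-hydroxy pyranones.

**Compound list**
1 | pentan-3-one | CCC(=O)CC | starting material
2 | propanoic acid | CCC(=O)O | starting material
3 | 4,6-dimethylnonane-3,5,7-trione (stereoisomer mixture, not isolated) | CCC(=O)C(C)C(=O)C(C)C(=O)CC | intermediate
4 | 2,6-diethyl-3,5-dimethyl-4H-pyran-4-one | CCc1oc(CC)c(C)c(=O)c1C | intermediate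
5 | N-methoxy-N-methylpropanamide | CCC(=O)N(C)OC | starting material
6 | sodium 2-ethyl-6-ethylidene-3,5-dimethyl-6H-pyran-4-olate (lateral sodium dienolate of 4, not isolated) | CC=C1OC(CC)=C(C)C([O-])=C1C.[Na+] | intermediate
7 | 2-ethyl-3,5-dimethyl-6-(3-oxopentan-2-yl)-4H-pyran-4-one (racemic) | CCc1oc(C(C)C(=O)CC)c(C)c(=O)c1C | intermediate
8 | 2-ethyl-6-[(2R,3R)-3-hydroxypentan-2-yl]-3,5-dimethyl-4H-pyran-4-one | CCc1oc([C@H](C)[C@H](O)CC)c(C)c(=O)c1C | intermediate
9 | methyl (R)-3-hydroxy-2-methylpropanoate | COC(=O)[C@H](C)CO | starting material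
10 | methyl (R)-3-[(tert-butyldimethylsilyl)oxy]-2-methylpropanoate | COC(=O)[C@H](C)CO[Si](C)(C)C(C)(C)C | intermediate
11 | (R)-3-[(tert-butyldimethylsilyl)oxy]-2-methylpropanal | O=C[C@H](C)CO[Si](C)(C)C(C)(C)C | intermediate
12 | lithium 2-ethyl-6-ethylidene-3,5-dimethyl-6H-pyran-4-olate (lateral lithium dienolate of 4, not isolated) | CC=C1OC(CC)=C(C)C([O-])=C1C.[Li+] | intermediate
13 | 6-[(2S,3S,4R)-5-[(tert-butyldimethylsilyl)oxy]-3-hydroxy-4-methylpentan-2-yl]-2-ethyl-3,5-dimethyl-4H-pyran-4-one | CCc1oc([C@@H](C)[C@@H](O)[C@H](C)CO[Si](C)(C)C(C)(C)C)c(C)c(=O)c1C | intermediate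
14 | 6-[(2S,3S,4R)-3,5-dihydroxy-4-methylpentan-2-yl]-2-ethyl-3,5-dimethyl-4H-pyran-4-one | CCc1oc([C@@H](C)[C@@H](O)[C@H](C)CO)c(C)c(=O)c1C | intermediate
15 | 2-(triphenylphosphoranylidene)propanal | CC(C=O)=P(c1ccccc1)(c1ccccc1)c1ccccc1 | starting material
16 | (2S,3R,4S)-4-(6-ethyl-3,5-dimethyl-4-oxo-4H-pyran-2-yl)-3-hydroxy-2-methylpentanal (not isolated) | CCc1oc([C@@H](C)[C@@H](O)[C@H](C)C=O)c(C)c(=O)c1C | intermediate
17 | (2E,4R,5S,6S)-6-(6-ethyl-3,5-dimethyl-4-oxo-4H-pyran-2-yl)-5-hydroxy-2,4-dimethylhept-2-enal | CCc1oc([C@@H](C)[C@@H](O)[C@H](C)/C=C(\C)C=O)c(C)c(=O)c1C | intermediate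
18 | dilithium (2R,3R)-2-(6-ethylidene-3,5-dimethyl-4-oxido-6H-pyran-2-yl)pentan-3-olate (dianion of 8, not isolated) | CC=C1OC([C@H](C)[C@H]([O-])CC)=C(C)C([O-])=C1C.[Li+].[Li+] | intermediate
19 | 2-ethyl-6-[(2S,3S,4R,5E)-3,7-dihydroxy-8-{6-[(2R,3R)-3-hydroxypentan-2-yl]-3,5-dimethyl-4-oxo-4H-pyran-2-yl}-4,6-dimethylnon-5-en-2-yl]-3,5-dimethyl-4H-pyran-4-one (mixture at C7 = Cf and C8 = Cg) | CCc1oc([C@@H](C)[C@@H](O)[C@H](C)/C=C(\C)C(O)C(C)c2oc([C@H](C)[C@H](O)CC)c(C)c(=O)c2C)c(C)c(=O)c1C | intermediate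
20 | 2-ethyl-6-[(2S,3S,4R,5E)-3-hydroxy-8-{6-[(2R,3R)-3-hydroxypentan-2-yl]-3,5-dimethyl-4-oxo-4H-pyran-2-yl}-4,6-dimethyl-7-oxonon-5-en-2-yl]-3,5-dimethyl-4H-pyran-4-one (mixture at C8 = Cg) | CCc1oc([C@@H](C)[C@@H](O)[C@H](C)/C=C(\C)C(=O)C(C)c2oc([C@H](C)[C@H](O)CC)c(C)c(=O)c2C)c(C)c(=O)c1C | intermediate
21 | 2-ethyl-6-[(2S,3S,4R,5E,7S,8R)-3,7-dihydroxy-8-{6-[(2R,3R)-3-hydroxypentan-2-yl]-3,5-dimethyl-4-oxo-4H-pyran-2-yl}-4,6-dimethylnon-5-en-2-yl]-3,5-dimethyl-4H-pyran-4-one | CCc1oc([C@@H](C)[C@@H](O)[C@H](C)/C=C(\C)[C@@H](O)[C@@H](C)c2oc([C@H](C)[C@H](O)CC)c(C)c(=O)c2C)c(C)c(=O)c1C | intermediate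
22 | transposed triol: 2-ethyl-6-[(2S,3S,4S,6E,8R)-3,5-dihydroxy-8-{6-[(2R,3R)-3-hydroxypentan-2-yl]-3,5-dimethyl-4-oxo-4H-pyran-2-yl}-4,6-dimethylnon-6-en-2-yl]-3,5-dimethyl-4H-pyran-4-one as both C5 (= Cd) epimers (not isolated) | CCc1oc([C@@H](C)[C@@H](O)[C@H](C)C(O)/C(C)=C/[C@@H](C)c2oc([C@H](C)[C@H](O)CC)c(C)c(=O)c2C)c(C)c(=O)c1C | intermediate
23 | 2-ethyl-6-[(1S)-1-{(2R,4S,5S,6R)-6-[(2E,4R)-4-{6-[(2R,3R)-3-hydroxypentan-2-yl]-3,5-dimethyl-4-oxo-4H-pyran-2-yl}pent-2-en-2-yl]-2-(4-methoxyphenyl)-5-methyl-1,3-dioxan-4-yl}ethyl]-3,5-dimethyl-4H-pyran-4-one (all-cis dioxane) | CCc1oc([C@@H](C)[C@@H](O3)[C@H](C)[C@@H](O[C@@H]3c4ccc(OC)cc4)/C(C)=C/[C@@H](C)c2oc([C@H](C)[C@H](O)CC)c(C)c(=O)c2C)c(C)c(=O)c1C | intermediate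
24 | 2-ethyl-6-[(2S,3S,4S,5R,6E,8R)-3,5-dihydroxy-8-{6-[(2R,3R)-3-hydroxypentan-2-yl]-3,5-dimethyl-4-oxo-4H-pyran-2-yl}-4,6-dimethylnon-6-en-2-yl]-3,5-dimethyl-4H-pyran-4-one | CCc1oc([C@@H](C)[C@@H](O)[C@H](C)[C@@H](O)/C(C)=C/[C@@H](C)c2oc([C@H](C)[C@H](O)CC)c(C)c(=O)c2C)c(C)c(=O)c1C | target

**Step count and risks**

Total steps: 13. Longest linear sequence: 10 (steps 4–13, from 9 to 24).

The three steps most likely to fail:

Step 3 (proposed new method). The ketone is dialkyl-like, so enantioface discrimination may be modest, and alkoxide could cause retro-Claisen cleavage. The fallback uses known chemistry, sets out from 7 and comes back at 8. Compound 7 is reduced with LiBH(sBu)3 in THF at −78 °C under Felkin–Anh substrate control to the racemic anti alcohol F1. This is esterified with (1S)-camphanic chloride (Et3N, DMAP, CH2Cl2) and the two diastereomeric esters are separated by chromatography or crystallisation. The camphanate of the (2S,3S)-alcohol F3 is set aside, and the camphanate of the (2R,3R)-alcohol F2 is cleaved with K2CO3 in MeOH to give 8.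

Step 6. The Felkin sense is reliable, but the simple anti/syn selectivity of the lateral lithium dienolate aldol is not established. The fallback sets out from the crude diastereomer mixture of 13 and comes back at pure 13. Mesylation (MsCl, Et3N, CH2Cl2) gives the mesylate F4, and DBU eliminates it through the lateral dienolate to the conjugated (E)-alkenylpyranone F5. Hydroboration with thexylborane in THF at 0 °C and oxidation with NaBO3·4H2O then puts the Cb hydroxyl back: syn addition of H and B across the E alkene gives Ca/Cb anti, and attack anti to the CH2OTBS group of the A(1,3)-minimised conformer gives Cb/Cc syn, which is 13.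

Step 11 (proposed new method). Cg may epimerise too slowly, carbonate may epimerise Cc through γ-deprotonation, or the sense of induction may be opposite (then the antipodal catalyst is used). The fallback uses known chemistry, sets out from 20 and comes back at 21. Luche reduction (NaBH4, CeCl3·7H2O, MeOH, −78 °C) is Felkin–Anh selective but not face selective for the two Cg epimers, so it gives 21 together with the (7R,8S) anti isomer F6. These are diastereomers and are separated by chromatography. F6 is oxidised back to 20 with MnO2, Cg is re-equilibrated with catalytic DBU, and the material is recycled.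

**Further compounds**
F1 | step 3 | racemic anti alcohol: 8 and its (2S,3S) enantiomer, 1:1 | CCc1oc([C@H](C)[C@H](O)CC)c(C)c(=O)c1C.CCc1oc([C@@H](C)[C@@H](O)CC)c(C)c(=O)c1C
F2 | step 3 | (2R,3R)-2-(6-ethyl-3,5-dimethyl-4-oxo-4H-pyran-2-yl)pentan-3-yl (1S)-camphanate | CCc1oc([C@H](C)[C@H](OC(=O)[C@@]23CC[C@@](C)(C(=O)O2)C3(C)C)CC)c(C)c(=O)c1C
F3 | step 3 | (2S,3S)-2-(6-ethyl-3,5-dimethyl-4-oxo-4H-pyran-2-yl)pentan-3-yl (1S)-camphanate | CCc1oc([C@@H](C)[C@@H](OC(=O)[C@@]23CC[C@@](C)(C(=O)O2)C3(C)C)CC)c(C)c(=O)c1C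
F4 | step 6 | mesylate of 13 (Ca/Cb diastereomer mixture, 4R) | CCc1oc(C(C)C(OS(C)(=O)=O)[C@H](C)CO[Si](C)(C)C(C)(C)C)c(C)c(=O)c1C
F5 | step 6 | 6-[(2E,4S)-5-[(tert-butyldimethylsilyl)oxy]-4-methylpent-2-en-2-yl]-2-ethyl-3,5-dimethyl-4H-pyran-4-one | CCc1oc(/C(C)=C/[C@H](C)CO[Si](C)(C)C(C)(C)C)c(C)c(=O)c1C
F6 | step 11 | (7R,8S) anti diastereomer of 21 | CCc1oc([C@@H](C)[C@@H](O)[C@H](C)/C=C(\C)[C@H](O)[C@H](C)c2oc([C@H](C)[C@H](O)CC)c(C)c(=O)c2C)c(C)c(=O)c1C
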